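Slowness was what these runs showed best: in both, Z was already falling at the earliest reading, so I could read its slow loss but not its making.

| flask | J | X | temperature | remark | time |
|---|---|---|---|---|---|
| midnight | 10 mM | 0.34 equiv | 5 °C | run made earlier |  |
| dawn | 10 mM | 0.75 equiv | 55 °C | run made earlier |  |
| alpha | 10 mM | 0.500 equiv | 100 °C |  | 5.0 min |
| delta | 10 mM | 0.500 equiv | 10 °C |  | 5.0 min |
| eta | 10 mM | 0.500 equiv | 40 °C |  | 5.0 min |
| epsilon | 10 mM | 0.500 equiv | 70 °C |  | 5.0 min |

| run | time / min | Z / % | J / % |
|---|---|---|---|
| midnight | 120 | 25.9 | 59.3 |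
| midnight | 240 | 20.8 | 53.5 |
| midnight | 360 | 16.8 | 49.6 |
| midnight | 480 | 14.0 | 45.9 |
| midnight | 600 | 11.2 | 44.2 |
| dawn | 4.00 | 63.0 | 25.5 |
| dawn | 12.0 | 55.4 | 18.3 |
| dawn | 25.0 | 46.8 | 13.0 |
| dawn | 40.0 | 40.6 | 9.8 |
| dawn | 50.0 | 36.7 | 8.0 |

(scatter of a reading: 0.3 percentage points)

- a species is counted by the J in it: one Q counts as two
- steps thought possible: J + X <-> Z; J + Z -> Q; J -> G

- which flask leads in amount of Z, in percent of the J charged ("all alike" within 1.5 percentage points) (alpha / delta / eta / epsilon / all alike)
- how much Z is there at the end, in percent of the J charged: alpha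
- how much Z is there at the end, in percent of the J charged: delta
- how much Z is there at the end, in percent of the J charged: eta
- how much Z is there at the end, in percent of the J charged: epsilon

Each Q swallows one J and one Z. So I neglected G and took the fall of J plus Z as Q formed. I divided that fall, at two per pair, by the summed product of the fractions J and Z over time. This gave the wear constant, w, the pairs lost per minute at unit fractions (a second-order decay). As readings, w was 0.00345 /min in the midnight run and 0.0684 /min in the dawn run, so its activation energy read 45.4 kJ/mol.

With 0.500 equiv of X fully bound, J and Z each stand at 0.500 and fall together. So I worked with what is left: the reciprocal of Z starts at 2 and grows by w times the time. That gave 22.0% for alpha, 36.9% for epsilon and 46.4% for eta. For delta it gave 49.4%, but that takes the binding as finished, and no reading timed the binding. I expected all four to come in somewhat lower. I chose eta, whose figure stood higher than those of epsilon and alpha, over the untimed figure for delta.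

The forecast named eta, with 19% for alpha, 42% for delta, 44.5% for eta and 34% for epsilon, and called its delta figure “limited by the uncertain” binding constant.

The flasks gave 18.1% for alpha, 31.3% for delta, 44.4% for eta and 33.9% for epsilon, so eta led.

    J + X ⇌ Z (K = 3100 /M, k = 9.50 /M/s, Ea = 42.0 kJ/mol, ΔH = −20.0 kJ/mol)
    J + Z → Q (k = 0.250 /M/s, Ea = 46.0 kJ/mol)
    J → G (k = 2.00 × 10⁻⁵ /s, Ea = 117 kJ/mol)
    (constants at 70 °C)

Eta had not come to rest. At 50.0 min its Z stood at 26.4%, and the wear rule gives 28.2%. Delta, lower than my figure, still held 36.6% of its charged X at 5.00 min. By 50.0 min its Z had risen to 44.0%, while alpha's had fallen to 2.45%.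

For the neighbour of alpha at 75 °C, the same reckoning gives w of 0.178 /min and Z of 34.6%. The computed flask held 31.3%.

(The data are calculated from invented constants; the scatter is artificial.)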